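**Retrosynthetic overview**

- The target is an achiral depside. The aryl ester bond between the ring A carbonyl and O4 of ring B is cut last, giving everninic acid 15 and benzyl olivetolate 14.
- The strategy rests on ring B: the carboxyl carbon C1 lies between the oxygen-bearing C2 and the pentyl-bearing C6. The C1–C6 pair is therefore read as an aryne that the C2 oxygen polarises.
- One three-component coupling on 3,5-bis(benzyloxy)benzyne makes both ring B carbon–carbon bonds: pentylmagnesium bromide forms C6–pentyl, then CO2 forms C1–carboxyl.
- The aryne precursor 5 comes from 1-fluoro-3,5-dimethoxybenzene by demethylation, benzylation and bromination.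
- No ring is built (both benzene rings are bought) and there is no stereocentre to set.

Key step: step 5

**Route**

Step 1
Reactants: 1 1-fluoro-3,5-dimethoxybenzene
Product: 2 5-fluorobenzene-1,3-diol
Conditions: BBr3 (3 equiv), CH2Cl2, −78 °C → rt; then ice/H2O
Reagents that add atoms: none
Why: Lewis-acid cleavage of aryl methyl ethers (BBr3 demethylation) proceeds through the aryloxyborane with bromide attack at methyl, and the aryl C–F bond is inert to it.

Step 2
Reactants: 2 5-fluorobenzene-1,3-diol; 3 benzyl bromide
Product: 4 1,3-bis(benzyloxy)-5-fluorobenzene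
Conditions: BnBr (2.2 equiv), K2CO3 (3 equiv), DMF, 60 °C
Reagents that add atoms: benzyl bromide, BrCc1ccccc1
Why: Williamson ether synthesis on both phenoxides with a reactive benzylic halide should be clean, since no other nucleophilic site is present.

Step 3
Reactants: 4 1,3-bis(benzyloxy)-5-fluorobenzene
Product: 5 1,5-bis(benzyloxy)-2-bromo-3-fluorobenzene
Conditions: NBS (1.0 equiv), MeCN, 0 °C → rt, dark
Reagents that add atoms: N-bromosuccinimide, O=C1CCC(=O)N1Br
Why: Electrophilic aromatic bromination should go to the position para to one benzyloxy group and ortho to the other (next to the small fluorine) rather than to the crowded position between both benzyloxy groups, and one equivalent of NBS limits a second bromination.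

Step 4
Reactants: 6 1-bromopentane
Product: 7 pentylmagnesium bromide
Conditions: Mg turnings (1.2 equiv), I2 (cat.), THF, 40 °C → reflux; titrate
Reagents that add atoms: magnesium, [Mg]
Why: Grignard formation by magnesium insertion into a primary alkyl bromide is routine.

Step 5
Reactants: 5 1,5-bis(benzyloxy)-2-bromo-3-fluorobenzene; 7 pentylmagnesium bromide; 8 carbon dioxide
Product: 12 2,4-bis(benzyloxy)-6-pentylbenzoic acid, via aryllithium 9 (not isolated), via aryne 10 (not isolated), via arylmagnesium bromide 11 (not isolated)
Conditions: n-BuLi (1.0 equiv), THF, −78 °C, 20 min; slow cannulation into 7 (3 equiv), THF, 0 °C → rt, then 40 °C; CO2 (dry gas), −20 °C → rt; 1 M HCl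
Reagents that add atoms: pentylmagnesium bromide, CCCCC[Mg]Br; carbon dioxide, O=C=O
Why: Bromine–lithium exchange at −78 °C is much faster than any attack on the benzyl ethers and gives the ortho-fluoro aryl anion 9; on warming in the Grignard solution it loses LiF to give aryne 10, pentylmagnesium bromide adds across the strained triple bond (carbomagnesiation), and the resulting arylmagnesium 11 is carboxylated by CO2. This is the known three-component aryne coupling: a 3-alkoxyaryne from an ortho-halo fluoroarene, organomagnesium addition, then electrophilic quench of the aryl anion. No ring is closed and no stereocentre is formed. The selectivity needed is regiochemical, and the benzyloxy group beside the triple bond secures it: it distorts the aryne and stabilises negative charge on the adjacent carbon by induction and by chelation of magnesium, so pentyl enters at the distal carbon (future C6) and the metal, hence the carboxyl, sits on the oxygen-flanked carbon (future C1); the second benzyloxy group is too remote to override this. Slow addition of 9 into excess 7 keeps the aryl anion from capturing the aryne itself, and the hindered arylmagnesium 11 still accepts the small electrophile CO2.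

Step 6
Reactants: 12 2,4-bis(benzyloxy)-6-pentylbenzoic acid
Product: 13 2,4-dihydroxy-6-pentylbenzoic acid (olivetolic acid)
Conditions: H2 (1 atm), 10% Pd/C, EtOAc, rt; filter, concentrate below 30 °C
Reagents that add atoms: none
Why: Catalytic hydrogenolysis cleaves both benzyl aryl ethers under neutral conditions, and working at room temperature avoids decarboxylation of the β-resorcylic acid.

Step 7
Reactants: 13 2,4-dihydroxy-6-pentylbenzoic acid; 3 benzyl bromide
Product: 14 benzyl 2,4-dihydroxy-6-pentylbenzoate
Conditions: BnBr (1.05 equiv), KHCO3 (1.2 equiv), DMF, rt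
Reagents that add atoms: benzyl bromide, BrCc1ccccc1
Why: Bicarbonate ionises only the carboxyl group, so SN2 O-alkylation of the carboxylate gives the benzyl ester while both phenols stay protonated and unreactive.

Step 8
Reactants: 14 benzyl 2,4-dihydroxy-6-pentylbenzoate; 15 everninic acid (2-hydroxy-4-methoxy-6-methylbenzoic acid)
Product: 17 benzyl 2-hydroxy-4-[(2-hydroxy-4-methoxy-6-methylbenzoyl)oxy]-6-pentylbenzoate, via mixed anhydride 16 (not isolated)
Conditions: (CF3CO)2O (3 equiv), toluene, rt; aq. NaHCO3 wash
Reagents that add atoms: none
Why: Trifluoroacetic anhydride-mediated esterification (the standard depside coupling) turns acid 15 into the aroyl trifluoroacetate 16, which acylates the unchelated 4-OH of 14, while the 2-OH of each partner is tied up in a hydrogen bond to its ortho carbonyl and any transient aryl trifluoroacetate is cleaved in the bicarbonate wash.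

Step 9
Reactants: 17 benzyl 2-hydroxy-4-[(2-hydroxy-4-methoxy-6-methylbenzoyl)oxy]-6-pentylbenzoate
Product: 18 2-hydroxy-4-[(2-hydroxy-4-methoxy-6-methylbenzoyl)oxy]-6-pentylbenzoic acid (target)
Conditions: H2 (1 atm), 10% Pd/C, EtOAc, rt
Reagents that add atoms: none
Why: Hydrogenolysis removes the benzyl ester under neutral conditions that leave the aryl ester (depside) link, the methyl ether and both phenols untouched.

**Compound list**

1 | 1-fluoro-3,5-dimethoxybenzene | COc1cc(F)cc(OC)c1 | starting material
2 | 5-fluorobenzene-1,3-diol | Oc1cc(O)cc(F)c1 | intermediate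
3 | benzyl bromide | BrCc1ccccc1 | starting material
4 | 1,3-bis(benzyloxy)-5-fluorobenzene | Fc1cc(OCc2ccccc2)cc(OCc2ccccc2)c1 | intermediate
5 | 1,5-bis(benzyloxy)-2-bromo-3-fluorobenzene | Fc1cc(OCc2ccccc2)cc(OCc2ccccc2)c1Br | intermediate
6 | 1-bromopentane | CCCCCBr | starting material
7 | pentylmagnesium bromide | CCCCC[Mg]Br | intermediate
8 | carbon dioxide | O=C=O | starting material
9 | [2,4-bis(benzyloxy)-6-fluorophenyl]lithium | [Li]c1c(F)cc(OCc2ccccc2)cc1OCc1ccccc1 | intermediate (not isolated)
10 | 3,5-bis(benzyloxy)benzyne | C1#CC(OCc2ccccc2)=CC(OCc2ccccc2)=C1 | intermediate (not isolated)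
11 | [2,4-bis(benzyloxy)-6-pentylphenyl]magnesium bromide | CCCCCc1cc(OCc2ccccc2)cc(OCc2ccccc2)c1[Mg]Br | intermediate (not isolated)
12 | 2,4-bis(benzyloxy)-6-pentylbenzoic acid | CCCCCc1cc(OCc2ccccc2)cc(OCc2ccccc2)c1C(=O)O | intermediate
13 | 2,4-dihydroxy-6-pentylbenzoic acid (olivetolic acid) | CCCCCc1cc(O)cc(O)c1C(=O)O | intermediate
14 | benzyl 2,4-dihydroxy-6-pentylbenzoate | CCCCCc1cc(O)cc(O)c1C(=O)OCc1ccccc1 | intermediate
15 | everninic acid (2-hydroxy-4-methoxy-6-methylbenzoic acid) | COc1cc(C)c(C(=O)O)c(O)c1 | starting material
16 | 2-hydroxy-4-methoxy-6-methylbenzoic trifluoroacetic anhydride | COc1cc(C)c(C(=O)OC(=O)C(F)(F)F)c(O)c1 | intermediate (not isolated)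
17 | benzyl 2-hydroxy-4-[(2-hydroxy-4-methoxy-6-methylbenzoyl)oxy]-6-pentylbenzoate | CCCCCc1cc(OC(=O)c2c(C)cc(OC)cc2O)cc(O)c1C(=O)OCc1ccccc1 | intermediate
18 | 2-hydroxy-4-[(2-hydroxy-4-methoxy-6-methylbenzoyl)oxy]-6-pentylbenzoic acid | CCCCCc1cc(OC(=O)c2c(C)cc(OC)cc2O)cc(O)c1C(=O)O | target

**Step count**

Total steps: 9. Longest linear sequence: 8 (steps 1, 2, 3, 5, 6, 7, 8, 9); step 4 is a one-step side branch.

**Steps most likely to fail**

Step 5. The fluoro aryl anion may add to the aryne in competition with the pentyl nucleophile, fluoride loss may be incomplete before the CO2 quench, or the surplus Grignard reagent may complicate isolation of the acid through its own carboxylation. The fallback abandons the aryne and installs the two carbon substituents one after the other; it sets out from 7 and returns at 12. Pentylmagnesium bromide 7 is coupled with commercially available 1,3-bis(benzyloxy)-5-bromobenzene F1 under PdCl2(dppf) catalysis in THF (Kumada coupling) to give 1,3-bis(benzyloxy)-5-pentylbenzene F2. NBS in MeCN should brominate F2 para to one benzyloxy group and next to the pentyl chain, giving 1,5-bis(benzyloxy)-2-bromo-3-pentylbenzene F3. Bromine–lithium exchange on F3 with n-BuLi in THF at −78 °C gives [2,4-bis(benzyloxy)-6-pentylphenyl]lithium F4, and F4 is quenched with CO2 and acidified to give 12.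

Step 8. The hydroxy acid may acylate itself through its own phenol, the hindered 2,6-disubstituted acyl group may transfer too slowly, or the chelated 2-OH of 14 may also be acylated. The fallback masks the ring A phenol and uses a preformed acid chloride; it sets out from 15 and returns at 18. Everninic acid 15 is benzylated twice with 3 and K2CO3 in DMF to give benzyl 2-(benzyloxy)-4-methoxy-6-methylbenzoate F5. The hindered ester of F5 is saponified with KOH in aqueous DMSO at 80 °C and acidified to give 2-(benzyloxy)-4-methoxy-6-methylbenzoic acid F6. Oxalyl chloride with catalytic DMF in CH2Cl2 converts F6 into 2-(benzyloxy)-4-methoxy-6-methylbenzoyl chloride F7, which is used crude. F7 acylates the 4-OH of 14 with Et3N and catalytic DMAP in CH2Cl2 to give benzyl 4-{[2-(benzyloxy)-4-methoxy-6-methylbenzoyl]oxy}-2-hydroxy-6-pentylbenzoate F8. Hydrogenolysis of F8 (H2, 10% Pd/C, EtOAc) removes both benzyl groups and gives 18 directly.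

Step 3. Bromine may enter the position between the two benzyloxy groups, or the ring may brominate twice. The fallback replaces electrophilic substitution by directed deprotonation; it sets out from 4 and returns at 9. Lithium 2,2,6,6-tetramethylpiperidide (LiTMP, 1.1 equiv) in THF at −78 °C should remove the ring proton flanked by fluorine and a benzyloxy group, which is the most acidic one. At this temperature the hindered amide base should leave the benzylic positions intact, so a [1,2]-Wittig rearrangement of the ethers is not expected. This gives aryllithium 9 directly, which is carried on as in step 5 to 12, so bromide 5 is bypassed and no new compound is made.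

**Further compounds**

F1 | step 5 | 1,3-bis(benzyloxy)-5-bromobenzene | Brc1cc(OCc2ccccc2)cc(OCc2ccccc2)c1
F2 | step 5 | 1,3-bis(benzyloxy)-5-pentylbenzene | CCCCCc1cc(OCc2ccccc2)cc(OCc2ccccc2)c1
F3 | step 5 | 1,5-bis(benzyloxy)-2-bromo-3-pentylbenzene | CCCCCc1cc(OCc2ccccc2)cc(OCc2ccccc2)c1Br
F4 | step 5 | [2,4-bis(benzyloxy)-6-pentylphenyl]lithium | CCCCCc1cc(OCc2ccccc2)cc(OCc2ccccc2)c1[Li]
F5 | step 8 | benzyl 2-(benzyloxy)-4-methoxy-6-methylbenzoate | COc1cc(C)c(C(=O)OCc2ccccc2)c(OCc2ccccc2)c1
F6 | step 8 | 2-(benzyloxy)-4-methoxy-6-methylbenzoic acid | COc1cc(C)c(C(=O)O)c(OCc2ccccc2)c1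
F7 | step 8 | 2-(benzyloxy)-4-methoxy-6-methylbenzoyl chloride | COc1cc(C)c(C(Cl)=O)c(OCc2ccccc2)c1
F8 | step 8 | benzyl 4-{[2-(benzyloxy)-4-methoxy-6-methylbenzoyl]oxy}-2-hydroxy-6-pentylbenzoate | CCCCCc1cc(OC(=O)c2c(C)cc(OC)cc2OCc2ccccc2)cc(O)c1C(=O)OCc1ccccc1
F0 | step 3 | none | none
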